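**Retrosynthetic overview**

- The oxirane (two C–O bonds, C5 and C6, carotenoid numbering) is made last, by face-selective oxygen transfer to the tetrasubstituted ring alkene of the complete C25 β,γ-unsaturated keto-polyenal. It is the only ring formed in the route.
- The C25 chain comes from a C11=C12 Wittig reaction between a C15 keto-phosphonium salt and the C10-dialdehyde.
- The C15 unit comes from a Meyer–Schuster rearrangement, which places the C8 oxygen, followed by deconjugation to the 5,6-alkene.
- The C6–C7 bond comes from alkynylation of (4R,6R)-actinol, which supplies the carbocycle and the C3 stereocenter.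

Assumption: (4R,6R)-actinol and the C10-dialdehyde, both industrial carotenoid intermediates, are taken as commercially available; positions are given in carotenoid numbering.

**Step 1**
Reactants: 1 (4R,6R)-4-hydroxy-2,2,6-trimethylcyclohexan-1-one; 2 (2E)-3-methylpent-2-en-4-yn-1-ol
Product: 4 (4R,6R)-1-[(3E)-5-hydroxy-3-methylpent-3-en-1-yn-1-yl]-2,2,6-trimethylcyclohexane-1,4-diol (both C1 epimers), via dilithio enynolate 3 (not isolated)
Conditions: 2 (2.5 equiv), n-BuLi (5.0 equiv), THF, −78 → 0 °C; then 1 (1.0 equiv), −78 °C → rt; aq NH4Cl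
Reagents that add atoms: none
Why: 1,2-addition of a lithium acetylide to a hindered cyclohexanone (Favorskii-type alkynylation); the excess reagent absorbs the free hydroxyl proton, the C3 carbinol center is untouched, and the new C6 carbinol center (mixture) is erased in step 2.

**Step 2**
Reactants: 4 (4R,6R)-1-[(3E)-5-hydroxy-3-methylpent-3-en-1-yn-1-yl]-2,2,6-trimethylcyclohexane-1,4-diol
Product: 6 (3E)-5-hydroxy-1-[(4R)-4-hydroxy-2,6,6-trimethylcyclohex-1-en-1-yl]-3-methylpent-3-en-2-one, via exocyclic dienone 5 (not isolated)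
Conditions: Au(IPr)NTf2 (2 mol %; IPr = 1,3-bis(2,6-diisopropylphenyl)imidazol-2-ylidene), MeOH/H2O 10:1, 50 °C; then DBU (0.3 equiv), THF, rt
Reagents that add atoms: water, O
Why: Meyer–Schuster rearrangement catalysed by monovalent gold (water adds to the activated alkyne at C8, the carbon remote from the carbinol and stabilised by the vinyl group, and the tertiary hydroxyl leaves as water) gives the strained exocyclic enone 5, which DBU deconjugates (γ-deprotonation at C5, α-protonation at C7) to the tetrasubstituted endocyclic β,γ-enone; no stereocenter is set and C3 is untouched.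

**Step 3**
Reactants: 6 (3E)-5-hydroxy-1-[(4R)-4-hydroxy-2,6,6-trimethylcyclohex-1-en-1-yl]-3-methylpent-3-en-2-one
Product: 8 [(2E)-5-[(4R)-4-hydroxy-2,6,6-trimethylcyclohex-1-en-1-yl]-3-methyl-4-oxopent-2-en-1-yl]triphenylphosphonium bromide, via allylic bromide 7 (not isolated)
Conditions: CBr4 (1.05 equiv), PPh3 (1.1 equiv), 2,6-lutidine (0.2 equiv), CH2Cl2, −30 → 0 °C; solvent switch to EtOAc, PPh3 (1.3 equiv), rt; filter the salt
Reagents that add atoms: carbon tetrabromide, BrC(Br)(Br)Br; triphenylphosphine, c1ccc(cc1)P(c1ccccc1)c1ccccc1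
Why: Appel bromination is selective for the primary allylic alcohol over the hindered secondary ring alcohol at low temperature, and the γ-bromo enone is then quaternised by PPh3 in an SN2 reaction, the salt precipitating free of the neutral by-products.

**Step 4**
Reactants: 8 [(2E)-5-[(4R)-4-hydroxy-2,6,6-trimethylcyclohex-1-en-1-yl]-3-methyl-4-oxopent-2-en-1-yl]triphenylphosphonium bromide; 9 (2E,4E,6E)-2,7-dimethylocta-2,4,6-trienedial
Product: 11 (2E,4E,6E,8E,10E)-13-[(4R)-4-hydroxy-2,6,6-trimethylcyclohex-1-en-1-yl]-2,7,11-trimethyl-12-oxotrideca-2,4,6,8,10-pentaenal, via phosphorus ylide 10 (not isolated)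
Conditions: 9 (3 equiv), 1,2-epoxybutane (10 equiv), EtOH, 70 °C, Ar, dark; chromatography (excess 9 recovered)
Reagents that add atoms: none
Why: Wittig olefination with a vinylogous acyl-stabilised ylide generated under neutral epoxide (Buddrus) conditions, the ketone analogue of the C5-ester chain extension of 9; excess 9 gives mono-olefination, the stabilised ylide gives the (E)-alkene at C11=C12, and the weak base leaves the β,γ-enone and the C7 methylene untouched.

**Step 5**
Reactants: 11 (2E,4E,6E,8E,10E)-13-[(4R)-4-hydroxy-2,6,6-trimethylcyclohex-1-en-1-yl]-2,7,11-trimethyl-12-oxotrideca-2,4,6,8,10-pentaenal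
Product: 12 (2E,4E,6E,8E,10E)-13-[(1S,4S,6R)-4-hydroxy-2,2,6-trimethyl-7-oxabicyclo[4.1.0]heptan-1-yl]-2,7,11-trimethyl-12-oxotrideca-2,4,6,8,10-pentaenal (CNP0310604.1; carotenoid descriptors 3S,5R,6S)
Conditions: fructose-derived Shi ketone (1,2:4,5-diacetonide, 3 equiv, of the enantiomeric series that gives 12), Oxone (2.5 equiv KHSO5, slow addition), NaHCO3 (pH 7.5–8), MeCN/dimethoxymethane/aq Na2EDTA, −5 → 0 °C, dark; neutral extractive work-up
Reagents that add atoms: potassium peroxymonosulfate (active component of Oxone), [K+].OOS(=O)(=O)[O-]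
Why: Proposed new method: reagent-controlled, anti-selective dioxirane epoxidation of the tetrasubstituted ring alkene of an unprotected 3-hydroxy-β end group that carries a 7-methylene-8-keto polyenal chain, a substrate class on which chiral-ketone epoxidation has not been shown. The electrophilic dioxirane transfers oxygen through a spiro transition state to the only electron-rich, non-conjugated alkene (the pentaene is deactivated by its two carbonyl termini, as in the selective ring epoxidation of retinal by peracids). Oxygen has to arrive on the face anti to the 3-hydroxyl, setting C5 (R) and C6 (S) against the modest intrinsic syn preference of such rings. The aqueous medium suppresses hydroxyl-directed delivery and the near-neutral buffer spares the base-labile β,γ-epoxy ketone. Closest known reaction type: Shi asymmetric epoxidation of trisubstituted cyclic alkenes.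

**Compound list**

1 | (4R,6R)-4-hydroxy-2,2,6-trimethylcyclohexan-1-one ((4R,6R)-actinol, trans) | O=C1[C@H](C)C[C@@H](O)CC1(C)C | starting material
2 | (2E)-3-methylpent-2-en-4-yn-1-ol | OC/C=C(\C)C#C | starting material
3 | dilithio derivative of 2 (lithium alkoxide plus lithium acetylide; not isolated) | [Li+].[Li+].[O-]C/C=C(\C)C#[C-] | intermediate
4 | (4R,6R)-1-[(3E)-5-hydroxy-3-methylpent-3-en-1-yn-1-yl]-2,2,6-trimethylcyclohexane-1,4-diol (C1 epimer mixture) | OC/C=C(\C)C#CC1(O)[C@H](C)C[C@@H](O)CC1(C)C | intermediate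
5 | (3E)-5-hydroxy-1-[(4R,6R)-4-hydroxy-2,2,6-trimethylcyclohexylidene]-3-methylpent-3-en-2-one (exocyclic alkene geometry mixed; not isolated) | OC/C=C(\C)C(=O)C=C1[C@H](C)C[C@@H](O)CC1(C)C | intermediate
6 | (3E)-5-hydroxy-1-[(4R)-4-hydroxy-2,6,6-trimethylcyclohex-1-en-1-yl]-3-methylpent-3-en-2-one | OC/C=C(\C)C(=O)CC1=C(C)C[C@@H](O)CC1(C)C | intermediate
7 | (3E)-5-bromo-1-[(4R)-4-hydroxy-2,6,6-trimethylcyclohex-1-en-1-yl]-3-methylpent-3-en-2-one (not isolated) | BrC/C=C(\C)C(=O)CC1=C(C)C[C@@H](O)CC1(C)C | intermediate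
8 | [(2E)-5-[(4R)-4-hydroxy-2,6,6-trimethylcyclohex-1-en-1-yl]-3-methyl-4-oxopent-2-en-1-yl]triphenylphosphonium bromide | [Br-].c1ccccc1[P+](c1ccccc1)(c1ccccc1)C/C=C(\C)C(=O)CC1=C(C)C[C@@H](O)CC1(C)C | intermediate
9 | (2E,4E,6E)-2,7-dimethylocta-2,4,6-trienedial (C10-dialdehyde) | C\C(C=O)=C/C=C/C=C(\C)C=O | starting material
10 | (3E)-1-[(4R)-4-hydroxy-2,6,6-trimethylcyclohex-1-en-1-yl]-3-methyl-5-(triphenyl-λ5-phosphanylidene)pent-3-en-2-one (ylide; not isolated) | c1ccccc1P(c1ccccc1)(c1ccccc1)=C/C=C(\C)C(=O)CC1=C(C)C[C@@H](O)CC1(C)C | intermediate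
11 | (2E,4E,6E,8E,10E)-13-[(4R)-4-hydroxy-2,6,6-trimethylcyclohex-1-en-1-yl]-2,7,11-trimethyl-12-oxotrideca-2,4,6,8,10-pentaenal | C\C(C=O)=C/C=C/C=C(C)/C=C/C=C(\C)C(=O)CC1=C(C)C[C@@H](O)CC1(C)C | intermediate
12 | (2E,4E,6E,8E,10E)-13-[(1S,4S,6R)-4-hydroxy-2,2,6-trimethyl-7-oxabicyclo[4.1.0]heptan-1-yl]-2,7,11-trimethyl-12-oxotrideca-2,4,6,8,10-pentaenal | C\C(C=O)=C/C=C/C=C(C)/C=C/C=C(\C)C(=O)C[C@@]12O[C@]1(C)C[C@@H](O)CC2(C)C | target

**Totals**

Total step count: 5. Longest linear sequence: 5 steps (1 → 4 → 6 → 8 → 11 → 12).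

**Steps most likely to fail, with fallbacks**

Step 5 (the proposed new epoxidation) is the most uncertain. The facial selectivity on a tetrasubstituted alkene next to a gem-dimethyl carbon may be low, the hindered alkene may react slowly, and the enal or polyene may be over-oxidised. The ketone enantiomer that gives the anti epoxide is chosen by trial. The fallback uses known chemistry, sets out from 11 and comes back at 12. Acetylation (Ac2O, pyridine, DMAP, 0 °C) gives the 3-O-acetate of 11 F1. Buffered peracid epoxidation (mCPBA, NaHCO3, CH2Cl2, 0 °C) then oxidises the ring alkene under substrate control to a separable mixture of syn and anti epoxy acetates. The anti isomer is expected to be the minor one (roughly 1:2 to 1:3), and the anti epoxy acetate, the 3-O-acetate of 12 F2, is isolated by HPLC. Enzymatic deacetylation (lipase or cholesterol esterase, pH 7 buffer, 37 °C) avoids base and returns 12. This costs yield but delivers authentic material.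

Step 2 can fail if gold catalysis on the free triol gives ethers, furans or incomplete rearrangement, or if deconjugation stalls. The fallback sets out from 4 and comes back at 6, replacing the rearrangement by a hydrosilylation–oxidation aldol surrogate. Trans-hydrosilylation ([Cp*Ru(MeCN)3]PF6, BnMe2SiH, acetone, 0 °C) places silicon on the alkyne carbon remote from the carbinol to give (4R,6R)-1-[(1Z,3E)-2-(benzyldimethylsilyl)-5-hydroxy-3-methylpenta-1,3-dien-1-yl]-2,2,6-trimethylcyclohexane-1,4-diol F3. Tamao–Fleming oxidation (TBAF, THF; then H2O2, KHCO3, MeOH) gives the β-hydroxy ketone (3E)-5-hydroxy-1-[(4R,6R)-1,4-dihydroxy-2,2,6-trimethylcyclohexyl]-3-methylpent-3-en-2-one F4. Acid-catalysed dehydration (p-TsOH cat., toluene, 40 °C), followed by the same DBU equilibration, gives 6.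

Step 4 can fail through a poor E/Z ratio at C11=C12, double olefination of 9, or a sluggish ylide. The fallback sets out from bromide 7 (worked up and isolated instead of being quaternised) and comes back at 11. Arbuzov reaction (P(OEt)3, 90 °C) gives diethyl [(2E)-5-[(4R)-4-hydroxy-2,6,6-trimethylcyclohex-1-en-1-yl]-3-methyl-4-oxopent-2-en-1-yl]phosphonate F5. Horner–Wadsworth–Emmons olefination with 9 (3 equiv) under Masamune–Roush conditions (LiCl, DBU, MeCN, 0 °C → rt) gives 11 with intrinsically higher E-selectivity and a water-soluble phosphate by-product.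

**Further compounds**

F1 | step 5 | 3-O-acetate of 11: (1R)-4-[(3E,5E,7E,9E,11E)-3,7,12-trimethyl-2,13-dioxotrideca-3,5,7,9,11-pentaen-1-yl]-3,5,5-trimethylcyclohex-3-en-1-yl acetate | C\C(C=O)=C/C=C/C=C(C)/C=C/C=C(\C)C(=O)CC1=C(C)C[C@@H](OC(C)=O)CC1(C)C
F2 | step 5 | 3-O-acetate of 12 (anti epoxy acetate) | C\C(C=O)=C/C=C/C=C(C)/C=C/C=C(\C)C(=O)C[C@@]12O[C@]1(C)C[C@@H](OC(C)=O)CC2(C)C
F3 | step 2 | (4R,6R)-1-[(1Z,3E)-2-(benzyldimethylsilyl)-5-hydroxy-3-methylpenta-1,3-dien-1-yl]-2,2,6-trimethylcyclohexane-1,4-diol (C1 epimer mixture) | OC/C=C(\C)/C(=C/C1(O)[C@H](C)C[C@@H](O)CC1(C)C)[Si](C)(C)Cc1ccccc1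
F4 | step 2 | (3E)-5-hydroxy-1-[(4R,6R)-1,4-dihydroxy-2,2,6-trimethylcyclohexyl]-3-methylpent-3-en-2-one (C1 epimer mixture) | OC/C=C(\C)C(=O)CC1(O)[C@H](C)C[C@@H](O)CC1(C)C
F5 | step 4 | diethyl [(2E)-5-[(4R)-4-hydroxy-2,6,6-trimethylcyclohex-1-en-1-yl]-3-methyl-4-oxopent-2-en-1-yl]phosphonate | CCOP(=O)(OCC)C/C=C(\C)C(=O)CC1=C(C)C[C@@H](O)CC1(C)C
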